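## The problem

Target 33 is a 6,7-seco-kauranoid. A cyclohexane (ring A) is spiro-joined at C10 to a δ-lactone (C10–C20–O–C7(=O)–C8–C9), and the lactone is fused across C8–C9 to a bicyclo[3.2.1]octane (rings C and D) that carries the C15 ketone and the exocyclic C16=C17 methylene. Seven stereocentres have to be set (C1, C4, C5, C8, C9, C10, C13), three of them quaternary (C4, C8, C10). In the isomer to be made, the C5 CH2OAc arm (C6), the C10–C9 bond, the C1 acetoxy group and the C4 methyl lie on one face of ring A, while C20 and the C4 CH2OH (C19) lie on the other.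

C4 and C5 are neighbours and can be set together. C5 can then steer C10, a C20 hydroxyl can steer the reduction at C1, the C1 oxygen can steer C9 and C8, and C13 follows from C8 once ring D closes. The hard relay is C10 to C9/C8: on a spiro 7,20-lactone the two faces of a C8=C9 olefin are flanked almost symmetrically by C1 and C5, so the facial bias has to be built in.

Several groups will not survive rough treatment:
- the α-methylene cyclopentanone (bases, amines, thiols);
- a β-keto lactone with a quaternary α-carbon (retro-Claisen cleavage, decarboxylation once opened);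
- an α-hydroxymethyl β-keto lactone (retro-aldol);
- two acetates next to a free primary alcohol (acyl migration).

The feature that opens the synthesis is ring A itself. C10–C1(O)–C2–C3 together with C4–C5 is the substitution pattern of a Diels–Alder adduct between a 2-silyloxydiene bearing C9 as a terminal ester and an (E)-2-methyl-4-oxybut-2-enal. That one step delivers the quaternary C4, C5 with its C6 arm, and an epimerisable C10.

## Retrosynthesis

**33 ⇒ 32 ⇒ 31 (C19–O–Si; C16=C17).** The free C19 hydroxyl is released last from silyl ether 32 under acidic fluoride, and the methylene is put onto bicyclic ketone 31 just before. The alternative of an earlier enone would expose the Michael acceptor to the thiolate, base and hydride steps. Ketone 31 has only one enolisable position (C16), so the methylenation needs no regiocontrol.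

**31 ⇒ 30 ⇒ 29 ⇒ 27 (C13–C16, with a transient C12–C16 bond).** Ring D is cut to diazoketone 29, which comes from acid 27; cyclopropyl ketone 30 is the intermediate. A cut at C15–C16 or C8–C15 would need a pre-functionalised C13, and no simple diene can place a substituent there in the ring C cycloaddition. The C8-bound carbenoid reaches C13 through a five-atom tether, and the precursor is simply a cyclohexene with a carboxyl group on C8. The forward steps must add the carbenoid across C12=C13 and then break C16–C12, not C16–C13.

**27/26 ⇒ 24 ⇒ 22 (C7–O20 made, C7–O1 broken).** The spiro lactone of 26 is traced to the fused 1,7-lactone 22 through thioester 24. The reason for the detour is the next cut: only a lactone tied to O1 fixes the geometry of the ring C cycloaddition. The transposition is made irreversible and unambiguous by passing through a dormant acyl donor (the C7 thioester) while O1 and O6 are acetylated and O20 is still silylated.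

**22 ⇒ 20 + 21 (C9–C11 and C8–C14).** Ring C is opened to butadiene 21 and the doubly activated unsaturated lactone 20. A spiro 7,20-lactone dienophile was rejected because its two faces are nearly equivalent. In 20 the lactone is cis-fused to ring A through O1 and the axial C10–C9 bond, so one olefin face is buried under ring A and only the convex face is open. Butadiene gives ring C at the right oxidation level, with the C12=C13 olefin exactly where ring D needs it. The forward reaction must overcome a neopentyl β-carbon.

**20 ⇒ 18 ⇒ 16 ⇒ 14 (C8=C9; C9 oxidation level).** The olefin is a Knoevenagel bond between a C9 aldehyde and a malonate on O1 (18). The aldehyde is taken from the γ-lactone carbonyl of 14 by thiolysis to 15/16 and thioester reduction; this frees the C6 hydroxyl, which is acetylated at once. Reducing an ester at C9 next to a second CH2OH on C10 would have created two primary alcohols that are hard to tell apart; the lactone keeps C9 and C20 distinct throughout.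

**14 ⇒ 13 ⇒ 12 ⇒ 11 (C1–H; C10–C20).** The C1 carbinol comes from hydroxyl-directed reduction of ketone 12, and C20 from an aldol of keto lactone 11 with formaldehyde. Alkylating a monocyclic keto ester would rely on a single neighbouring substituent. In 11 the ring-fusion enolate can only give the cis-fused product, which is the required C20-trans-to-C6 arrangement.

**11 ⇒ 9 ⇒ 7 (C9–O6 lactone; protecting groups).** Keto lactone 11 arises from adduct 7 by reduction of the formyl group, silylation (9) and one acid treatment that unmasks ketone and C6 hydroxyl and closes the lactone. C10 epimerises on the way, so its configuration in 7 does not matter.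

**7 ⇒ 3 + 6 (C5–C10 and C3–C4; ring A).** Ring A is cut to silyloxydiene 3 and enal 6. No other cut gives C4, C5 and the oxygen at C1 from two achiral four- and five-carbon pieces. The forward reaction needs a chiral Lewis acid that tolerates a silyl enol ether and controls the enal face.

**3 ⇐ 1; 6 ⇐ 4 + 5.** Diene 3 is made from keto ester 1 by loss of methanol (2) and silylation. Enal 6 is made by an (E)-selective Wittig reaction of aldehyde 4 with ylide 5.

## Roads not taken

**Alternative 1:** The cut is C13–C16 and C12–C16, and the key step is the rhodium-carbenoid cyclopropanation that gives cyclopropyl ketone A1.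
- Merits: it closes ring D in one step from a C8 carboxyl derivative, puts the ketone at C15 without redox correction, and uses the C12=C13 olefin that a butadiene cycloaddition leaves behind.
- Weak points: as the strategy-defining step it comes after every stereocentre except C13 is already in place. It says nothing about how ring A, the spiro centre or C9/C8 are made, and the later opening must break C16–C12 selectively.
- Comparison: for ring D this road is as good as anything available, and the chosen plan adopts it unchanged (steps 21 and 22; 30 is the C19 tert-butyldiphenylsilyl analogue of A1). What the chosen plan adds is an answer to the earlier and harder problem, the C4/C5/C10 triad.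

**Alternative 2:** The cut is C12–C13, and the key step is an N-heterocyclic-carbene Stetter addition of a C12 aldehyde to C13 of a ring D cyclopentenone, giving dione ester A2.
- Merits: catalytic C–C bond formation without diazo chemistry, a pre-formed ring D, and a possible catalyst-controlled C13.
- Weak points: A2 carries a C12 ketone the target lacks, so one of two hindered ketones must be removed selectively. The quaternary C8, bearing the cyclopentenone, the ester and C9, has to be made by an intermolecular bond to a carbon next to the spiro centre with no obvious control of C8 or C9. The lactone is still open.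
- Comparison: this road is better in avoiding diazomethane and in convergence. The chosen plan sets against it that C8 and C9 are set together in one suprafacial cycloaddition on a rigid dienophile, and that ring C arrives at the correct oxidation level.

**Alternative 3:** The cut is C8–C9 and C13–C14, and the key step is a thermal ester-tethered Diels–Alder reaction of an α-propargyl acrylate on O20 with a 2-silyloxydiene on C10, giving A3.
- Merits: the lactone, ring C and the quaternary C8 form at once, and the propargyl group is ready for an enol–alkyne closure that gives ring D with its methylene. In step count from ring A this is the shortest road.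
- Weak points: the diene hangs on the spiro centre and can present either face, because C1 and C5 flank it almost equally, so C9 is not secured. Ester-tethered cycloadditions need forcing temperatures. A3 has oxygen at C12 to remove and lacks oxygen at C15, which calls for two late redox corrections.
- Comparison: the chosen plan is longer by the lactone transposition. Against that it sets a dienophile with only one accessible face and no surplus or missing oxygen.

Key step: step 4

Assumption: the relative configuration is taken as written (C6 arm trans to C20 and to C19 on ring A, H9 on the C1 side of the lactone, ring C cis-fused to the lactone); all stereochemical arguments refer to that isomer, and kaurane numbering is used for positions.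

## Steps

Step 1
Reactants: 1 methyl 5-methoxy-3-oxopentanoate
Product: 2 methyl 3-oxopent-4-enoate
Conditions: TsOH·H2O (cat.), hydroquinone (cat.), 110 °C, 20 mmHg, distil
Reagents that add atoms: none
Why: Acid-catalysed β-elimination of methanol from the β-methoxy ketone gives the Nazarov reagent, which is distilled out as it forms to limit polymerisation.

Step 2
Reactants: 2 methyl 3-oxopent-4-enoate
Product: 3 methyl (2Z)-3-[(tert-butyldimethylsilyl)oxy]penta-2,4-dienoate
Conditions: TBSOTf, Et3N, Et2O, 0 °C
Reagents that add atoms: tert-butyldimethylsilyl trifluoromethanesulfonate, CC(C)(C)[Si](C)(C)OS(=O)(=O)C(F)(F)F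
Why: Soft enolisation and O-silylation of the hydrogen-bonded β-keto ester enol should give the (2Z) dienol ether, in which the ester sits on the outside of the s-cis diene.

Step 3
Reactants: 4 [(tert-butyldimethylsilyl)oxy]acetaldehyde; 5 2-(triphenylphosphoranylidene)propanal
Product: 6 (2E)-4-[(tert-butyldimethylsilyl)oxy]-2-methylbut-2-enal
Conditions: PhMe, 90 °C
Reagents that add atoms: none
Why: Wittig olefination with a stabilised formyl ylide is (E)-selective and stops at the enal because the product aldehyde is conjugated and α-branched.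

Step 4
Reactants: 3 methyl (2Z)-3-[(tert-butyldimethylsilyl)oxy]penta-2,4-dienoate; 6 (2E)-4-[(tert-butyldimethylsilyl)oxy]-2-methylbut-2-enal
Product: 7 ring A cycloadduct, methyl (1S,5S,6S)-2-[(tert-butyldimethylsilyl)oxy]-6-{[(tert-butyldimethylsilyl)oxy]methyl}-5-formyl-5-methylcyclohex-2-ene-1-carboxylate
Conditions: (R)-1-(2-methylphenyl)-3,3-diphenyltetrahydro-1H,3H-pyrrolo[1,2-c][1,3,2]oxazaborole (20 mol%), (CF3SO2)2NH (20 mol%), CH2Cl2, −78 → −40 °C
Reagents that add atoms: none
Why: The protonated oxazaborolidine binds the formyl oxygen of 6 anti to C4, with a formyl C–H···O contact that holds the s-trans enal over one phenyl ring and lowers its LUMO. The diene terminus C10 (β-carbon of the silyl enol ether, largest HOMO coefficient) bonds to the enal β-carbon C5 slightly ahead of C3–C4 in a concerted, asynchronous, suprafacial [4+2] addition. Ring A is closed by the cycloaddition itself as a cyclohexene, with the silyloxy carbon C1 para to the formyl-bearing C4. The closest known reaction type is the oxazaborolidinium-catalysed Diels–Alder reaction of 2-silyloxydienes, including Nazarov-derived dienol ethers, with α-substituted enals. The relative configuration of C4 and C5 comes from the (E)-olefin, so formyl (C19) ends trans to the C6 arm. Their absolute configuration comes from the catalyst: by the accepted pre-transition-state model the (R)-catalyst should expose the C4-Si/C5-Si face. C10 is set by endo placement of the formyl group (ester cis to formyl), but it is epimerisable and is reset in step 7. The step needs cycloaddition to win over Mukaiyama-type silyl transfer; the bulky tert-butyldimethylsilyl group, the non-nucleophilic counter-ion and low temperature should secure this.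

Step 5
Reactants: 7 ring A cycloadduct
Product: 8 C19 alcohol
Conditions: NaBH4, MeOH/THF, −40 °C
Reagents that add atoms: none
Why: Chemoselective borohydride reduction of the neopentyl aldehyde; the methyl ester and the silyl enol ether are inert at this temperature.

Step 6
Reactants: 8 C19 alcohol
Product: 9 C19 tert-butyldiphenylsilyl ether
Conditions: TBDPSCl, imidazole, DMAP (cat.), DMF, 23 °C
Reagents that add atoms: tert-butyl(chloro)diphenylsilane, CC(C)(C)[Si](Cl)(c1ccccc1)c1ccccc1
Why: Silylation of the only hydroxyl installs a group that outlasts acid, Lewis acids and fluoride treatments of the tert-butyldimethylsilyl ethers and is removed only at the end.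

Step 7
Reactants: 9 C19 tert-butyldiphenylsilyl ether
Product: 11 cis-fused keto γ-lactone, via hydroxy keto ester 10 (not isolated)
Conditions: TsOH·H2O (0.2 equiv), MeOH, 23 °C; then PhMe, 60 °C
Reagents that add atoms: none
Why: Acid methanolysis cleaves the silyl enol ether and the primary tert-butyldimethylsilyl ether but not the tert-butyldiphenylsilyl ether. C10 of the β-keto ester epimerises through its enol, and the C6 hydroxyl then closes the five-membered lactone (transesterification), which can only be cis-fused.

Step 8
Reactants: 11 cis-fused keto γ-lactone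
Product: 12 C20 hydroxymethyl keto lactone
Conditions: 37% aq. CH2O, KHCO3 (cat.), THF, 0 → 23 °C
Reagents that add atoms: formaldehyde, C=O
Why: Aldol hydroxymethylation of the β-keto lactone enolate. Formaldehyde must add to the convex face, anti to the lactone bond at C5 and to the axial C4 methyl, so C20 enters trans to the C6 arm and the lactone stays cis-fused; mild bicarbonate limits retro-aldol loss.

Step 9
Reactants: 12 C20 hydroxymethyl keto lactone
Product: 13 C1,C20 diol lactone
Conditions: Me4NBH(OAc)3, MeCN/AcOH, −30 °C
Reagents that add atoms: none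
Why: Evans–Saksena hydroxyl-directed reduction. The C20 alkoxyborohydride delivers hydride to the C1 ketone from the C20 face, giving the 1,3-anti diol with C1–OH cis to C9; the lactone is not reduced.

Step 10
Reactants: 13 C1,C20 diol lactone
Product: 14 C20 tert-butyldimethylsilyl ether
Conditions: TBSCl, imidazole, CH2Cl2, 0 °C
Reagents that add atoms: tert-butyl(chloro)dimethylsilane, CC(C)(C)[Si](C)(C)Cl
Why: Selective silylation of the primary hydroxyl over the secondary C1 hydroxyl, which is flanked by the quaternary C10.

Step 11
Reactants: 14 C20 tert-butyldimethylsilyl ether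
Product: 15 C9 S-ethyl thioester diol
Conditions: AlMe3, EtSH, CH2Cl2, 0 → 23 °C; Rochelle salt work-up at 0 °C
Reagents that add atoms: ethanethiol, CCS
Why: Dimethylaluminium ethanethiolate opens the γ-lactone by acyl substitution, driven by the Al–O bond. This puts C9 at a reducible acyl level and frees the C6 hydroxyl.

Step 12
Reactants: 15 C9 S-ethyl thioester diol
Product: 16 C6 acetate thioester
Conditions: AcCl, 2,4,6-collidine, CH2Cl2, −78 °C
Reagents that add atoms: acetyl chloride, CC(=O)Cl
Why: Fast acetylation of the unhindered primary hydroxyl with a non-nucleophilic base traps it before it can re-close onto the thioester; the hindered C1 hydroxyl is left free.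

Step 13
Reactants: 16 C6 acetate thioester; 17 3-(tert-butoxy)-3-oxopropanoic acid
Product: 18 C1 tert-butyl malonate thioester
Conditions: DCC, DMAP (cat.), CH2Cl2, 0 → 23 °C
Reagents that add atoms: none
Why: Carbodiimide esterification of the hindered secondary alcohol. Malonic half-esters acylate such alcohols readily because activation passes through the alkoxycarbonylketene.

Step 14
Reactants: 18 C1 tert-butyl malonate thioester
Product: 20 fused unsaturated 1,7-lactone, via malonate aldehyde 19 (not isolated)
Conditions: Et3SiH, Pd/C, acetone, 23 °C; filter; piperidine (cat.), AcOH (cat.), PhMe, 4 Å MS, 23 → 50 °C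
Reagents that add atoms: none
Why: Fukuyama reduction turns the thioester into the aldehyde without touching esters or silyl ethers. The tethered malonate then condenses with it (intramolecular Knoevenagel, six-membered ring), which works even at a neopentyl aldehyde.

Step 15
Reactants: 20 fused unsaturated 1,7-lactone; 21 buta-1,3-diene
Product: 22 tricyclic 1,7-lactone cycloadduct
Conditions: Et2AlCl, CH2Cl2, −40 → 0 °C, excess 21
Reagents that add atoms: none
Why: Lewis-acid-promoted Diels–Alder reaction of a chelating alkylidene malonate-type dienophile. The lactone is cis-fused to ring A through O1 and the axial C10–C9 bond, so the inner olefin face is covered by ring A (axial H at C2, axial C4 methyl) and butadiene must add to the convex face. Suprafacial addition sets C9 and C8 together, with C11 and C14 away from ring A and the ester carbon C15 cis to H9.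

Step 16
Reactants: 22 tricyclic 1,7-lactone cycloadduct
Product: 23 C7 thioester diol
Conditions: AlMe3, EtSH, CH2Cl2, 0 → 23 °C
Reagents that add atoms: ethanethiol, CCS
Why: The aluminium thiolate converts the 1,7-lactone into the C7 S-ethyl thioester and frees O1; it also cleaves the C6 acetate, while the tert-butyl ester should resist. The thioester is a dormant acyl donor that keeps the identity of C7 fixed.

Step 17
Reactants: 23 C7 thioester diol
Product: 24 C7 thioester diacetate
Conditions: Ac2O, DMAP, pyridine, 23 °C
Reagents that add atoms: acetic anhydride, CC(=O)OC(C)=O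
Why: Acetylation installs both acetates of the target at C1 and C6. The thioester does not acylate alcohols without a thiophilic metal, so O1 cannot re-close the lactone.

Step 18
Reactants: 24 C7 thioester diacetate
Product: 26 spiro 7,20-lactone tert-butyl ester, via C20 hydroxy thioester 25 (not isolated)
Conditions: HF·pyridine, pyridine, THF, 0 → 23 °C; then AgOCOCF3, Na2HPO4, PhMe, 23 → 60 °C
Reagents that add atoms: none
Why: Acidic fluoride removes the tert-butyldimethylsilyl ether in the presence of the tert-butyldiphenylsilyl ether and without acetate migration. Monovalent silver then activates the thioester for six-membered lactonisation onto O20 (thioester lactonisation of the Masamune type), the only free hydroxyl, so the transposition is irreversible.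

Step 19
Reactants: 26 spiro 7,20-lactone tert-butyl ester
Product: 27 C15 carboxylic acid
Conditions: CF3CO2H/CH2Cl2 (1:4), 0 → 23 °C
Reagents that add atoms: none
Why: Acidolysis of the tert-butyl ester by loss of isobutene; lactone, acetates and the tert-butyldiphenylsilyl ether tolerate brief exposure, and the acid is kept cold to avoid decarboxylation.

Step 20
Reactants: 27 C15 carboxylic acid
Product: 29 diazoketone, via acid chloride 28 (not isolated)
Conditions: (COCl)2, DMF (cat.), CH2Cl2, 0 °C; concentrate; CH2N2 (excess), Et2O, 0 °C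
Reagents that add atoms: diazomethane, C=[N+]=[N-]
Why: Acylation of diazomethane by the acid chloride (first stage of an Arndt–Eistert sequence). The quaternary α-carbon rules out ketene formation, and excess diazomethane scavenges HCl.

Step 21
Reactants: 29 diazoketone
Product: 30 cyclopropyl ketone
Conditions: Rh2(OAc)4 (2 mol%), CH2Cl2, 23 °C, slow addition
Reagents that add atoms: none
Why: Intramolecular carbenoid cyclopropanation of a γ,δ-unsaturated diazoketone. C16 can reach the C12=C13 olefin only on the ring C face that carries C15, so the configuration at C13 (and C12, C16) follows from C8.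

Step 22
Reactants: 30 cyclopropyl ketone
Product: 31 bicyclo[3.2.1]octan-15-one
Conditions: SmI2, THF/MeOH, −78 °C
Reagents that add atoms: none
Why: Reductive cleavage of an α-cyclopropyl ketone through its ketyl. The C16–C13 bond lies almost in the carbonyl plane of the five-membered ring, whereas C16–C12 is twisted roughly 50° out of it and overlaps with the ketyl, so C16–C12 should break. Methanol protonates the C12 carbanion and the enolate, and C13 is untouched.

Step 23
Reactants: 31 bicyclo[3.2.1]octan-15-one
Product: 32 α-methylene ketone silyl ether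
Conditions: (CH2O)n, N-methylanilinium trifluoroacetate, THF, 65 °C
Reagents that add atoms: formaldehyde (as paraformaldehyde), C=O
Why: Mannich-type α-methylenation (iminium addition to the enol, then β-elimination of the amine). C16 is the only enolisable position, and the mildly acidic medium spares lactone, acetates and silyl ether.

Step 24
Reactants: 32 α-methylene ketone silyl ether
Product: 33 target
Conditions: HF·pyridine, THF, 0 → 23 °C
Reagents that add atoms: none
Why: Acidic fluoride desilylation of the primary tert-butyldiphenylsilyl ether; the absence of base avoids conjugate addition to the enone and acetyl migration to C19.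

## Compound list

1 | methyl 5-methoxy-3-oxopentanoate | COCCC(=O)CC(=O)OC | starting material
2 | methyl 3-oxopent-4-enoate | C=CC(=O)CC(=O)OC | intermediate
3 | methyl (2Z)-3-[(tert-butyldimethylsilyl)oxy]penta-2,4-dienoate | COC(=O)/C=C(\O[Si](C)(C)C(C)(C)C)C=C | intermediate
4 | [(tert-butyldimethylsilyl)oxy]acetaldehyde | O=CCO[Si](C)(C)C(C)(C)C | starting material
5 | 2-(triphenylphosphoranylidene)propanal | CC(C=O)=P(c1ccccc1)(c1ccccc1)c1ccccc1 | starting material
6 | (2E)-4-[(tert-butyldimethylsilyl)oxy]-2-methylbut-2-enal | O=C/C(C)=C/CO[Si](C)(C)C(C)(C)C | intermediate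
7 | methyl (1S,5S,6S)-2-[(tert-butyldimethylsilyl)oxy]-6-{[(tert-butyldimethylsilyl)oxy]methyl}-5-formyl-5-methylcyclohex-2-ene-1-carboxylate (formyl trans to the silyloxymethyl arm, ester cis to formyl) | COC(=O)[C@@H]1C(O[Si](C)(C)C(C)(C)C)=CC[C@](C)(C=O)[C@H]1CO[Si](C)(C)C(C)(C)C | intermediate
8 | methyl (1S,5S,6S)-2-[(tert-butyldimethylsilyl)oxy]-6-{[(tert-butyldimethylsilyl)oxy]methyl}-5-(hydroxymethyl)-5-methylcyclohex-2-ene-1-carboxylate | COC(=O)[C@@H]1C(O[Si](C)(C)C(C)(C)C)=CC[C@](C)(CO)[C@H]1CO[Si](C)(C)C(C)(C)C | intermediate
9 | methyl (1S,5S,6S)-2-[(tert-butyldimethylsilyl)oxy]-6-{[(tert-butyldimethylsilyl)oxy]methyl}-5-{[(tert-butyldiphenylsilyl)oxy]methyl}-5-methylcyclohex-2-ene-1-carboxylate | COC(=O)[C@@H]1C(O[Si](C)(C)C(C)(C)C)=CC[C@](C)(CO[Si](c2ccccc2)(c2ccccc2)C(C)(C)C)[C@H]1CO[Si](C)(C)C(C)(C)C | intermediate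
10 | methyl (5S,6S)-5-{[(tert-butyldiphenylsilyl)oxy]methyl}-6-(hydroxymethyl)-5-methyl-2-oxocyclohexane-1-carboxylate (C1 epimerising, drawn as first formed) | COC(=O)[C@@H]1C(=O)CC[C@](C)(CO[Si](c2ccccc2)(c2ccccc2)C(C)(C)C)[C@H]1CO | intermediate (not isolated)
11 | (3aS,4S,7aR)-4-{[(tert-butyldiphenylsilyl)oxy]methyl}-4-methylhexahydro-2-benzofuran-1,7-dione (cis-fused C9(=O)–O–C6 lactone, C1 ketone) | O=C2[C@H]1C(=O)CC[C@](C)(CO[Si](c3ccccc3)(c3ccccc3)C(C)(C)C)[C@H]1CO2 | intermediate
12 | 7a-(hydroxymethyl) derivative of 11: C20 CH2OH on C10 trans to the lactone CH2 (C6), lactone cis-fused | O=C2[C@@]1(CO)C(=O)CC[C@](C)(CO[Si](c3ccccc3)(c3ccccc3)C(C)(C)C)[C@H]1CO2 | intermediate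
13 | diol lactone: 12 with the C1 ketone reduced, C1–OH cis to the lactone carbonyl (C9) and trans to C20 | O=C2[C@@]1(CO)[C@@H](O)CC[C@](C)(CO[Si](c3ccccc3)(c3ccccc3)C(C)(C)C)[C@H]1CO2 | intermediate
14 | 13 with C20–OH as tert-butyldimethylsilyl ether | O=C2[C@@]1(CO[Si](C)(C)C(C)(C)C)[C@@H](O)CC[C@](C)(CO[Si](c3ccccc3)(c3ccccc3)C(C)(C)C)[C@H]1CO2 | intermediate
15 | ring A S-ethyl thioester (C9) with free C1–OH and C6–OH, C20 silyl ether, C19 silyl ether | CCSC(=O)[C@@]1(CO[Si](C)(C)C(C)(C)C)[C@@H](O)CC[C@](C)(CO[Si](c2ccccc2)(c2ccccc2)C(C)(C)C)[C@H]1CO | intermediate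
16 | 15 with C6–OH acetylated | CCSC(=O)[C@@]1(CO[Si](C)(C)C(C)(C)C)[C@@H](O)CC[C@](C)(CO[Si](c2ccccc2)(c2ccccc2)C(C)(C)C)[C@H]1COC(C)=O | intermediate
17 | 3-(tert-butoxy)-3-oxopropanoic acid (mono-tert-butyl malonate) | CC(C)(C)OC(=O)CC(=O)O | starting material
18 | 16 with C1–OH esterified as tert-butyl malonate | CCSC(=O)[C@@]1(CO[Si](C)(C)C(C)(C)C)[C@@H](OC(=O)CC(=O)OC(C)(C)C)CC[C@](C)(CO[Si](c2ccccc2)(c2ccccc2)C(C)(C)C)[C@H]1COC(C)=O | intermediate
19 | C9 aldehyde corresponding to 18 | O=C[C@@]1(CO[Si](C)(C)C(C)(C)C)[C@@H](OC(=O)CC(=O)OC(C)(C)C)CC[C@](C)(CO[Si](c2ccccc2)(c2ccccc2)C(C)(C)C)[C@H]1COC(C)=O | intermediate (not isolated)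
20 | fused α-(tert-butoxycarbonyl)-α,β-unsaturated δ-lactone O1–C7(=O)–C8=C9 on ring A (C6 acetate, C20 and C19 silyl ethers) | CC(C)(C)OC(=O)C2=C[C@@]1(CO[Si](C)(C)C(C)(C)C)[C@@H](OC2=O)CC[C@](C)(CO[Si](c3ccccc3)(c3ccccc3)C(C)(C)C)[C@H]1COC(C)=O | intermediate
21 | buta-1,3-diene | C=CC=C | starting material
22 | tricyclic cycloadduct: ring C cyclohexene (C12=C13) cis-fused to the 1,7-lactone, C8 bearing CO2tBu cis to H9 | CC(C)(C)OC(=O)[C@]23CC=CC[C@H]2[C@@]1(CO[Si](C)(C)C(C)(C)C)[C@@H](OC3=O)CC[C@](C)(CO[Si](c4ccccc4)(c4ccccc4)C(C)(C)C)[C@H]1COC(C)=O | intermediate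
23 | ring-opened C7 S-ethyl thioester with free C1–OH and C6–OH | CC(C)(C)OC(=O)[C@]2(C(=O)SCC)CC=CC[C@H]2[C@@]1(CO[Si](C)(C)C(C)(C)C)[C@@H](O)CC[C@](C)(CO[Si](c3ccccc3)(c3ccccc3)C(C)(C)C)[C@H]1CO | intermediate
24 | 23 as C1,C6 diacetate | CC(C)(C)OC(=O)[C@]2(C(=O)SCC)CC=CC[C@H]2[C@@]1(CO[Si](C)(C)C(C)(C)C)[C@@H](OC(C)=O)CC[C@](C)(CO[Si](c3ccccc3)(c3ccccc3)C(C)(C)C)[C@H]1COC(C)=O | intermediate
25 | 24 with free C20–OH | CC(C)(C)OC(=O)[C@]2(C(=O)SCC)CC=CC[C@H]2[C@@]1(CO)[C@@H](OC(C)=O)CC[C@](C)(CO[Si](c3ccccc3)(c3ccccc3)C(C)(C)C)[C@H]1COC(C)=O | intermediate (not isolated)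
26 | spiro 7,20-lactone with ring C cyclohexene, C8–CO2tBu, C1 and C6 acetates, C19 silyl ether | CC(C)(C)OC(=O)[C@]23CC=CC[C@H]2[C@@]1(COC3=O)[C@@H](OC(C)=O)CC[C@](C)(CO[Si](c4ccccc4)(c4ccccc4)C(C)(C)C)[C@H]1COC(C)=O | intermediate
27 | C15 carboxylic acid corresponding to 26 | OC(=O)[C@]23CC=CC[C@H]2[C@@]1(COC3=O)[C@@H](OC(C)=O)CC[C@](C)(CO[Si](c4ccccc4)(c4ccccc4)C(C)(C)C)[C@H]1COC(C)=O | intermediate
28 | C15 acid chloride | ClC(=O)[C@]23CC=CC[C@H]2[C@@]1(COC3=O)[C@@H](OC(C)=O)CC[C@](C)(CO[Si](c4ccccc4)(c4ccccc4)C(C)(C)C)[C@H]1COC(C)=O | intermediate (not isolated)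
29 | C8 diazoacetyl compound (diazoketone) | [N-]=[N+]=CC(=O)[C@]23CC=CC[C@H]2[C@@]1(COC3=O)[C@@H](OC(C)=O)CC[C@](C)(CO[Si](c4ccccc4)(c4ccccc4)C(C)(C)C)[C@H]1COC(C)=O | intermediate
30 | pentacyclic cyclopropyl ketone (C16 bonded to C12 and C13, C15 ketone) | [C@H]14C(=O)[C@]23C[C@H]1[C@H]4C[C@H]2[C@@]1(COC3=O)[C@@H](OC(C)=O)CC[C@](C)(CO[Si](c5ccccc5)(c5ccccc5)C(C)(C)C)[C@H]1COC(C)=O | intermediate
31 | bicyclo[3.2.1]octan-15-one spirolactone (C16 and C12 methylene), C19 silyl ether | C1C(=O)[C@]23C[C@H]1CC[C@H]2[C@@]1(COC3=O)[C@@H](OC(C)=O)CC[C@](C)(CO[Si](c4ccccc4)(c4ccccc4)C(C)(C)C)[C@H]1COC(C)=O | intermediate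
32 | 16-methylene-15-ketone, C19 tert-butyldiphenylsilyl ether of the target | C=C1C(=O)[C@]23C[C@H]1CC[C@H]2[C@@]1(COC3=O)[C@@H](OC(C)=O)CC[C@](C)(CO[Si](c4ccccc4)(c4ccccc4)C(C)(C)C)[C@H]1COC(C)=O | intermediate
33 | CNP0370815.4: 1,6-diacetoxy-19-hydroxy-15-oxo-6,7-seco-kaur-16-en-7,20-olide in the configuration of the stated structure | C=C1C(=O)[C@]23C[C@H]1CC[C@H]2[C@@]1(COC3=O)[C@@H](OC(C)=O)CC[C@](C)(CO)[C@H]1COC(C)=O | target

## Step count and least certain steps

Total: 24 steps. Longest linear sequence: 23 steps (steps 1, 2 and 4–24 from 1); enal 6 is made in one side step (step 3).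

**Step 4 (key step).** The ester on the diene terminus lowers its nucleophilicity and the enal is α,β-disubstituted, so the cycloaddition may be slow. Silyl transfer (Mukaiyama–Michael or aldol pathways) or loss of enantioselectivity at the higher temperature then needed could take over. The fallback keeps the same two ring bonds but uses an ester-free diene and brings in C9 afterwards through the C6 oxygen. It sets out from 6. With the same catalyst, 6 reacts with 2-[(tert-butyldimethylsilyl)oxy]buta-1,3-diene F1 (from but-3-en-2-one, TBSOTf, Et3N) to give the 4-silyloxycyclohexene carbaldehyde F2. NaBH4 gives alcohol F3, and TBDPSCl gives silyl ether F4. TsOH in methanol unmasks the hydroxy ketone F5. Methyl chloroformate and pyridine give the C6 methyl carbonate F6. NaH in THF equilibrates the ketone enolates, and the C10 enolate, the only one within reach, is acylated intramolecularly to give the β-keto γ-lactone. The fallback comes back to the route at 11.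

**Step 15.** Bond formation at C9 next to the quaternary C10 may be too slow for an alkylidene malonate-type dienophile, and a stronger Lewis acid would endanger the tert-butyl ester and the silyl ethers. The face of attack is not in doubt; the rate is. The fallback uses a far more nucleophilic diene and removes its oxygen afterwards. It sets out from 20. Heating 20 with diene F1 in toluene should give the C12 silyl enol ether cycloadduct F7 (C11 bonded to C9, olefin C12=C13). CsF and PhNTf2 convert it to the enol triflate F8. Reduction with Pd(OAc)2, PPh3, HCO2H and Bu3N replaces the triflate by hydrogen. The fallback comes back to the route at 22.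

**Step 16.** The lactone carbonyl sits on the quaternary C8, so thiolysis may stall, or the tert-butyl ester may be lost on forcing. The fallback opens the lactone with hydroxide and carries C7 as an allyl ester. It sets out from 22. LiOH in aqueous THF opens the lactone and cleaves the C6 acetate. Alkylating the carboxylate with allyl bromide in DMF, which cannot re-close the lactone, gives the allyl ester diol F9. Ac2O/DMAP gives diacetate F10. Pd(PPh3)4 and morpholine free the acid F11. HF·pyridine gives the C20 hydroxy acid F12, which is lactonised with EDC and DMAP. The fallback comes back to the route at 26.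

**Step 11.** The γ-hydroxy thioester may re-close to the lactone during work-up, before the C6 hydroxyl is acetylated; the hindered carbonyl may also open slowly. The fallback uses an amide that does not re-lactonise under base. It sets out from 14. Me(MeO)NH·HCl and AlMe3 give the hydroxy Weinreb amide F13. Selective acetylation gives the C6 acetate F14. Cp2Zr(H)Cl reduces the amide in the presence of the acetate to the β-hydroxy aldehyde F15. Esterification with 17 (DCC, DMAP) gives the malonate aldehyde. The fallback comes back to the route at 19, which condenses to 20 as in step 14.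

**Step 22.** Cleavage of the other cyclopropane bond (C16–C13) would give a bicyclo[2.2.2]octanone, and over-reduction of the ketone is possible. The fallback avoids the cyclopropane altogether and forms C13–C16 by enolate carbopalladation. It sets out from 27. The acid chloride 28 reacts with Me2CuLi at −78 °C to give methyl ketone F16. TBSOTf and Et3N give the enol silane F17. Pd(OAc)2 in MeCN (divalent palladium, cycloalkenylation of the silyl enol ether onto C13 followed by β-hydride elimination) gives the bicyclo[3.2.1]octenone F18 with a C11=C12 olefin. Hydrogenation over Pd/C saturates the olefin. The fallback comes back to the route at 31.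

## Further compounds

F1 | step 4 | 2-[(tert-butyldimethylsilyl)oxy]buta-1,3-diene | C=CC(=C)O[Si](C)(C)C(C)(C)C
F2 | step 4 | (1S,6S)-4-[(tert-butyldimethylsilyl)oxy]-6-{[(tert-butyldimethylsilyl)oxy]methyl}-1-methylcyclohex-3-ene-1-carbaldehyde | C1C(O[Si](C)(C)C(C)(C)C)=CC[C@](C)(C=O)[C@H]1CO[Si](C)(C)C(C)(C)C
F3 | step 4 | [(1S,6S)-4-[(tert-butyldimethylsilyl)oxy]-6-{[(tert-butyldimethylsilyl)oxy]methyl}-1-methylcyclohex-3-en-1-yl]methanol | C1C(O[Si](C)(C)C(C)(C)C)=CC[C@](C)(CO)[C@H]1CO[Si](C)(C)C(C)(C)C
F4 | step 4 | tert-butyldiphenylsilyl ether of F3 | C1C(O[Si](C)(C)C(C)(C)C)=CC[C@](C)(CO[Si](c2ccccc2)(c2ccccc2)C(C)(C)C)[C@H]1CO[Si](C)(C)C(C)(C)C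
F5 | step 4 | (3S,4S)-4-{[(tert-butyldiphenylsilyl)oxy]methyl}-3-(hydroxymethyl)-4-methylcyclohexan-1-one | C1C(=O)CC[C@](C)(CO[Si](c2ccccc2)(c2ccccc2)C(C)(C)C)[C@H]1CO
F6 | step 4 | methyl carbonate of F5 at the C6 oxygen | C1C(=O)CC[C@](C)(CO[Si](c2ccccc2)(c2ccccc2)C(C)(C)C)[C@H]1COC(=O)OC
F7 | step 15 | C12 tert-butyldimethylsilyl enol ether analogue of 22 (olefin C12=C13) | CC(C)(C)OC(=O)[C@]23CC=C(O[Si](C)(C)C(C)(C)C)C[C@H]2[C@@]1(CO[Si](C)(C)C(C)(C)C)[C@@H](OC3=O)CC[C@](C)(CO[Si](c4ccccc4)(c4ccccc4)C(C)(C)C)[C@H]1COC(C)=O
F8 | step 15 | C12 enol triflate analogue of 22 | CC(C)(C)OC(=O)[C@]23CC=C(OS(=O)(=O)C(F)(F)F)C[C@H]2[C@@]1(CO[Si](C)(C)C(C)(C)C)[C@@H](OC3=O)CC[C@](C)(CO[Si](c4ccccc4)(c4ccccc4)C(C)(C)C)[C@H]1COC(C)=O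
F9 | step 16 | C7 allyl ester with free C1–OH and C6–OH (ring-opened 22) | CC(C)(C)OC(=O)[C@]2(C(=O)OCC=C)CC=CC[C@H]2[C@@]1(CO[Si](C)(C)C(C)(C)C)[C@@H](O)CC[C@](C)(CO[Si](c3ccccc3)(c3ccccc3)C(C)(C)C)[C@H]1CO
F10 | step 16 | C1,C6 diacetate of F9 | CC(C)(C)OC(=O)[C@]2(C(=O)OCC=C)CC=CC[C@H]2[C@@]1(CO[Si](C)(C)C(C)(C)C)[C@@H](OC(C)=O)CC[C@](C)(CO[Si](c3ccccc3)(c3ccccc3)C(C)(C)C)[C@H]1COC(C)=O
F11 | step 16 | C7 carboxylic acid from F10 (C20 silyl ether retained) | CC(C)(C)OC(=O)[C@]2(C(=O)O)CC=CC[C@H]2[C@@]1(CO[Si](C)(C)C(C)(C)C)[C@@H](OC(C)=O)CC[C@](C)(CO[Si](c3ccccc3)(c3ccccc3)C(C)(C)C)[C@H]1COC(C)=O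
F12 | step 16 | C20 hydroxy C7 acid | CC(C)(C)OC(=O)[C@]2(C(=O)O)CC=CC[C@H]2[C@@]1(CO)[C@@H](OC(C)=O)CC[C@](C)(CO[Si](c3ccccc3)(c3ccccc3)C(C)(C)C)[C@H]1COC(C)=O
F13 | step 11 | C9 N-methoxy-N-methylamide with free C1–OH and C6–OH | CON(C)C(=O)[C@@]1(CO[Si](C)(C)C(C)(C)C)[C@@H](O)CC[C@](C)(CO[Si](c2ccccc2)(c2ccccc2)C(C)(C)C)[C@H]1CO
F14 | step 11 | C6 acetate of F13 | CON(C)C(=O)[C@@]1(CO[Si](C)(C)C(C)(C)C)[C@@H](O)CC[C@](C)(CO[Si](c2ccccc2)(c2ccccc2)C(C)(C)C)[C@H]1COC(C)=O
F15 | step 11 | C9 aldehyde with free C1–OH and C6 acetate | O=C[C@@]1(CO[Si](C)(C)C(C)(C)C)[C@@H](O)CC[C@](C)(CO[Si](c2ccccc2)(c2ccccc2)C(C)(C)C)[C@H]1COC(C)=O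
F16 | step 22 | C8 acetyl (methyl ketone) analogue of 29 | CC(=O)[C@]23CC=CC[C@H]2[C@@]1(COC3=O)[C@@H](OC(C)=O)CC[C@](C)(CO[Si](c4ccccc4)(c4ccccc4)C(C)(C)C)[C@H]1COC(C)=O
F17 | step 22 | tert-butyldimethylsilyl enol ether of F16 | C=C(O[Si](C)(C)C(C)(C)C)[C@]23CC=CC[C@H]2[C@@]1(COC3=O)[C@@H](OC(C)=O)CC[C@](C)(CO[Si](c4ccccc4)(c4ccccc4)C(C)(C)C)[C@H]1COC(C)=O
F18 | step 22 | bicyclo[3.2.1]oct-11-en-15-one analogue of 31 (olefin C11=C12) | C1C(=O)[C@]23C[C@H]1C=C[C@H]2[C@@]1(COC3=O)[C@@H](OC(C)=O)CC[C@](C)(CO[Si](c4ccccc4)(c4ccccc4)C(C)(C)C)[C@H]1COC(C)=O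
A1 | alternative 1 | pentacyclic cyclopropyl ketone with C19 tert-butyldimethylsilyl ether | [C@H]14C(=O)[C@]23C[C@H]1[C@H]4C[C@H]2[C@@]1(COC3=O)[C@@H](OC(C)=O)CC[C@](C)(CO[Si](C)(C)C(C)(C)C)[C@H]1COC(C)=O
A2 | alternative 2 | bicyclo[3.2.1]octane-12,15-dione C7 methyl ester with C20 and C19 silyl ethers | C1C(=O)[C@]2(C(=O)OC)C[C@H]1C(=O)C[C@H]2[C@@]1(CO[Si](C)(C)C(C)(C)C)[C@@H](OC(C)=O)CC[C@](C)(CO[Si](C)(C)C(C)(C)C)[C@H]1COC(C)=O
A3 | alternative 3 | tricyclic spirolactone C12 silyl enol ether with C8 propargyl group | C#CC[C@]23CCC(O[Si](C)(C)C(C)(C)C)=C[C@H]2[C@@]1(COC3=O)[C@@H](OC(C)=O)CC[C@](C)(CO[Si](C)(C)C(C)(C)C)[C@H]1COC(C)=O
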